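**Strategy.** The target's quinone ring is read as a four-carbon squarate unit (C1=O, C2–OMe, C3–H, C4=O) joined to a 1,1-disubstituted alkene (C5–H, C6 bearing the side chain). Everything rests on closing the ring between the C4 carbonyl carbon and C5. The precursor is a 4-alkenyl-4-hydroxy-3-methoxycyclobutenone, a strained ring absent from the target and built only to be cleaved. Heating opens it to a dienylketene whose 6π-electrocyclisation forms the C4–C5 bond and delivers the fully oxygenated hydroquinone, oxidised in the same flask. The alkenyl partner, a chiral oxido-vinyllithium, comes from enantioselective 2-bromoallylation of tetradecanal; its carbinol stereocentre is never touched again.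

Key step: step 6

Assumption: the B-(2-bromoallyl)diazaborolidine from the (S,S)-bis-sulfonamide is taken to attack the si face of an unbranched aldehyde (allyl unit remote from the tolylsulfonyl group in the chair transition state); the configuration of 4 is to be checked as its Mosher esters, and the (R,R)-controller is used if the sense proves opposite.

**Step 1**
Reactants: 1 2,3-dibromopropene
Product: 2 tributyl(2-bromoprop-2-en-1-yl)stannane
Conditions: Bu3SnH, LiN(iPr)2, THF, 0 °C; then 1, −78 °C
Reagents that add atoms: tributylstannyllithium, [Li][Sn](CCCC)(CCCC)CCCC (made in the flask from Bu3SnH and LiN(iPr)2)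
Why: The soft stannyl anion displaces the allylic bromide (nucleophilic substitution of an allylic halide by a tin anion) far faster than it touches the vinylic C–Br bond at −78 °C.

**Step 2**
Reactants: 2 tributyl(2-bromoprop-2-en-1-yl)stannane; 3 tetradecanal
Product: 4 (R)-2-bromoheptadec-1-en-4-ol
Conditions: (S,S)-N,N'-bis(p-tolylsulfonyl)-1,2-diphenylethane-1,2-diamine (recovered), BBr3, CH2Cl2, 0 °C to rt, volatiles removed; 2, CH2Cl2, rt; then 3, −78 °C; pH 7 buffer
Reagents that add atoms: none
Why: Corey enantioselective 2-haloallylation: Sn-to-B allyl transfer gives the B-(2-bromoallyl)-1,3,2-diazaborolidine, which adds to the aldehyde through a closed chair six-membered transition state in which the C2-symmetric bis-sulfonamide exposes the si face, setting C4 as R, while the low temperature suppresses β-bromo elimination to allene.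

**Step 3**
Reactants: 5 dimethyl squarate
Product: 7 3-methoxycyclobut-3-ene-1,2-dione, via hydroxycyclobutenone 6 (not isolated)
Conditions: LiAlH(OtBu)3, THF, −78 °C; 1 M HCl quench; crude 6, conc. HCl (cat.), CH2Cl2, rt; used fresh
Reagents that add atoms: none
Why: Known reduction–hydrolysis route from dialkyl squarates to alkyl semisquarates: the bulky hydride adds 1,2 to one of the two equivalent carbonyls, then acid ionises the allylic hydroxyl, water captures the methoxy-stabilised cation at the former C2 and methanol is lost, leaving the 1,2-dione with hydrogen on the ring.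

**Step 4**
Reactants: 4 (R)-2-bromoheptadec-1-en-4-ol; 7 3-methoxycyclobut-3-ene-1,2-dione
Product: 9 4-hydroxy-4-[(4R)-4-hydroxyheptadec-1-en-2-yl]-3-methoxycyclobut-2-en-1-one (both epimers at the ring carbinol carbon), via dianion 8 (not isolated)
Conditions: t-BuLi (3.1 equiv), Et2O, −78 °C; cannulated into 7 (1.2 equiv), THF, −78 °C; sat. aq. NH4Cl at −78 °C
Reagents that add atoms: none
Why: One equivalent of t-BuLi deprotonates the hydroxyl and two effect Br/Li exchange to the γ-lithiooxy vinyllithium, which adds 1,2 to the ketone-like carbonyl next to the methoxy-bearing carbon of 7 (the other carbonyl is deactivated as a vinylogous ester), the known regioselective organolithium addition to 3-alkoxycyclobutenediones; the new ring carbinol centre forms as both epimers, which converge in step 6.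

**Step 5**
Reactants: 9 4-hydroxy-4-[(4R)-4-hydroxyheptadec-1-en-2-yl]-3-methoxycyclobut-2-en-1-one
Product: 10 (4R)-2-(1-hydroxy-2-methoxy-4-oxocyclobut-2-en-1-yl)heptadec-1-en-4-yl acetate
Conditions: Ac2O (1.2 equiv), pyridine, DMAP (cat.), CH2Cl2, 0 °C
Reagents that add atoms: acetic anhydride, CC(=O)OC(C)=O
Why: DMAP-catalysed acyl transfer acetylates the unhindered secondary hydroxyl much faster than the fully substituted ring carbinol flanked by a carbonyl and two sp2 carbons, so one equivalent of anhydride at 0 °C should stop at the monoacetate without touching the stereocentre.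

**Step 6**
Reactants: 10 (4R)-2-(1-hydroxy-2-methoxy-4-oxocyclobut-2-en-1-yl)heptadec-1-en-4-yl acetate
Product: 14 target, via dienylketene 11 (not isolated), via cyclohexadienone 12 (not isolated), via hydroquinone 13 (not isolated)
Conditions: p-xylene (degassed, 0.02 M), 138 °C; cooled; Ag2O, Et2O, rt
Reagents that add atoms: none
Why: Heating effects a 4π conrotatory electrocyclic opening of the bond between the carbonyl carbon and the carbinol carbon of the cyclobutenone to give dienylketene 11, whose ketene carbon then bonds to the terminal CH2 of the alkenyl group in a thermal 6π disrotatory electrocyclisation (the six-membered ring is closed by this one C–C bond) to dienone 12, which enolises to hydroquinone 13; Ag2O then removes two hydrogens to give the quinone. The closest known reaction type is the Moore thermal ring expansion of 4-alkenyl-4-hydroxycyclobutenones to hydroquinones. No stereocentre is created: both ring-carbinol epimers of 10 give the same ketene, and the acetoxy-bearing centre is remote from every bond change. The step needs torquoselectivity, since the alkenyl group must rotate inward to lie cis to the ketenyl carbon, and this is secured by the hydroxyl, a donor that prefers outward rotation. The positions of OMe, H and the side chain on the new ring are fixed by the substitution pattern of the four-membered ring, so the closure has no regiochemical choice.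

**Compound list**
1 | 2,3-dibromopropene | C=C(Br)CBr | starting material
2 | tributyl(2-bromoprop-2-en-1-yl)stannane | C=C(Br)C[Sn](CCCC)(CCCC)CCCC | intermediate
3 | tetradecanal | CCCCCCCCCCCCCC=O | starting material
4 | (R)-2-bromoheptadec-1-en-4-ol | CCCCCCCCCCCCC[C@H](CC(Br)=C)O | intermediate
5 | dimethyl squarate (3,4-dimethoxycyclobut-3-ene-1,2-dione) | COC1=C(OC)C(=O)C1=O | starting material
6 | 4-hydroxy-2,3-dimethoxycyclobut-2-en-1-one (racemic, not isolated) | COC1=C(OC)C(O)C1=O | intermediate
7 | 3-methoxycyclobut-3-ene-1,2-dione (methyl semisquarate) | COC1=CC(=O)C1=O | intermediate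
8 | lithium (R)-2-lithioheptadec-1-en-4-olate (dianion, not isolated) | CCCCCCCCCCCCC[C@H](CC([Li])=C)O[Li] | intermediate
9 | 4-hydroxy-4-[(4R)-4-hydroxyheptadec-1-en-2-yl]-3-methoxycyclobut-2-en-1-one (both epimers at ring C4) | CCCCCCCCCCCCC[C@H](CC(=C)C1(O)C(OC)=CC1=O)O | intermediate
10 | (4R)-2-(1-hydroxy-2-methoxy-4-oxocyclobut-2-en-1-yl)heptadec-1-en-4-yl acetate (both epimers at ring C1) | CCCCCCCCCCCCC[C@H](CC(=C)C1(O)C(OC)=CC1=O)OC(C)=O | intermediate
11 | (4R)-2-[(1Z)-1-hydroxy-2-methoxy-4-oxobuta-1,3-dien-1-yl]heptadec-1-en-4-yl acetate (dienylketene, not isolated) | CCCCCCCCCCCCC[C@H](CC(=C)/C(O)=C(OC)\C=C=O)OC(C)=O | intermediate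
12 | (2R)-1-(2-hydroxy-3-methoxy-5-oxocyclohexa-1,3-dien-1-yl)pentadecan-2-yl acetate (not isolated) | CCCCCCCCCCCCC[C@H](CC1=C(O)C(OC)=CC(=O)C1)OC(C)=O | intermediate
13 | (2R)-1-(2,5-dihydroxy-3-methoxyphenyl)pentadecan-2-yl acetate (hydroquinone, not isolated) | CCCCCCCCCCCCC[C@H](Cc1cc(O)cc(OC)c1O)OC(C)=O | intermediate
14 | (2R)-1-(5-methoxy-3,6-dioxocyclohexa-1,4-dien-1-yl)pentadecan-2-yl acetate | CCCCCCCCCCCCC[C@H](CC1=CC(=O)C=C(OC)C1=O)OC(C)=O | target

**Step count.** Total: 6 steps. Longest linear sequence: 5 steps (1, 2, 4, 5, 6); step 3 is a one-step branch.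

**Steps most likely to fail**

Step 4. After the addition the side-chain lithium alkoxide sits six atoms from the methoxy-bearing ring carbon and may displace methoxide by addition–elimination. Aggregation of the dianion may also slow the addition enough for attack at the other carbonyl or deprotonation of the ring C–H to compete. The fallback sets out from 4 and masks the oxygen: Et3SiCl and imidazole in CH2Cl2 should give (R)-[(2-bromoheptadec-1-en-4-yl)oxy]triethylsilane F1. Br/Li exchange on F1 (t-BuLi, 2 equiv, Et2O, kept at −78 °C so that a 1,4 O-to-C silyl shift stays slow) and addition to 7 should give 4-hydroxy-3-methoxy-4-[(4R)-4-(triethylsilyloxy)heptadec-1-en-2-yl]cyclobut-2-en-1-one F2. HF·pyridine in THF at 0 °C then frees the secondary hydroxyl and the route is rejoined at 9.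

Step 6. Ring opening with the alkenyl group rotating outward would place the hydroxyl next to the ketene, which is then captured as a five-membered lactone instead of closing to the carbocycle; the unsubstituted ketene terminus may also be lost to intermolecular reactions. The fallback sets out from 10 and blocks the lactone path structurally: Me3SiOTf and 2,6-lutidine in CH2Cl2 at −78 °C should give (4R)-2-[2-methoxy-4-oxo-1-(trimethylsilyloxy)cyclobut-2-en-1-yl]heptadec-1-en-4-yl acetate F3. On heating in toluene at 110 °C, a wrongly rotated ketene from F3 can only re-close, so the material should funnel to (2R)-1-[5-hydroxy-3-methoxy-2-(trimethylsilyloxy)phenyl]pentadecan-2-yl acetate F4. Oxidative desilylation of F4 with (NH4)2Ce(NO3)6 in MeCN/H2O at 0 °C comes back to the route at 14.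

Step 2. Enantioface discrimination may be insufficient for an unbranched aldehyde, the sense may be opposite to the one assumed, or the 2-bromoallylborane may eliminate to allene before it adds. The fallback sets out from 3 and fixes the configuration by kinetic resolution. Me3SI and NaH in DMSO/THF (Corey–Chaykovsky) should give racemic 2-tridecyloxirane F5. Hydrolytic kinetic resolution with (R,R)-(salen)Co(OAc) [salen = N,N'-bis(3,5-di-tert-butylsalicylidene)cyclohexane-1,2-diamine dianion] and 0.55 equiv of water should hydrolyse the (S)-epoxide and leave (R)-2-tridecyloxirane F6. Opening with LiC≡CH·H2NCH2CH2NH2 in DMSO gives (R)-heptadec-1-yn-4-ol F7. Markovnikov addition of HI (NaI, Me3SiCl, H2O, MeCN) gives (R)-2-iodoheptadec-1-en-4-ol F8. Treated with t-BuLi (3 equiv) as in step 4, F8 gives the same dianion, so the route is rejoined at 8.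

**Further compounds**
F1 | step 4 | (R)-[(2-bromoheptadec-1-en-4-yl)oxy]triethylsilane | CCCCCCCCCCCCC[C@H](CC(Br)=C)O[Si](CC)(CC)CC
F2 | step 4 | 4-hydroxy-3-methoxy-4-[(4R)-4-(triethylsilyloxy)heptadec-1-en-2-yl]cyclobut-2-en-1-one | CCCCCCCCCCCCC[C@H](CC(=C)C1(O)C(OC)=CC1=O)O[Si](CC)(CC)CC
F3 | step 6 | (4R)-2-[2-methoxy-4-oxo-1-(trimethylsilyloxy)cyclobut-2-en-1-yl]heptadec-1-en-4-yl acetate | CCCCCCCCCCCCC[C@H](CC(=C)C1(O[Si](C)(C)C)C(OC)=CC1=O)OC(C)=O
F4 | step 6 | (2R)-1-[5-hydroxy-3-methoxy-2-(trimethylsilyloxy)phenyl]pentadecan-2-yl acetate | CCCCCCCCCCCCC[C@H](Cc1cc(O)cc(OC)c1O[Si](C)(C)C)OC(C)=O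
F5 | step 2 | racemic 2-tridecyloxirane | CCCCCCCCCCCCCC1CO1
F6 | step 2 | (R)-2-tridecyloxirane | CCCCCCCCCCCCC[C@@H]1CO1
F7 | step 2 | (R)-heptadec-1-yn-4-ol | CCCCCCCCCCCCC[C@H](CC#C)O
F8 | step 2 | (R)-2-iodoheptadec-1-en-4-ol | CCCCCCCCCCCCC[C@H](CC(I)=C)O
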